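In the elm run links stood above over-reaction product at 2.00 h, 24% against 5%, and below it at 15.0 h, 7% against 35%. So I took the share S of links in links plus over-reaction product (the selectivity) to be a matter of how long links had stood.

| flask | first end groups | second end groups | protic impurity | temperature | remark | time |
|---|---|---|---|---|---|---|
| elm | 0.024 M | 0.0216 M | 0.024 M | 25 °C | run made earlier |  |
| birch | 0.036 M | 0.0216 M | 0.024 M | 25 °C | run made earlier |  |
| zeta | 0.024 M | 0.0216 M (fed, over 10 h) | 0.0240 M |  | the addition at −5 °C, then warmed to 25 °C; the feed brings no volume worth counting | 15 h |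
| alpha | 0.024 M (in portions, 5, over 10 h) | 0.0216 M | 0.0240 M | 25 °C | first portion at the start, last at 10 h | 15 h |
| beta | 0.024 M | 0.0216 M | 0.0240 M | 25 °C | everything together at the start | 15 h |
| theta | 0.024 M (fed, over 10 h) | 0.0216 M | 0.0240 M | 25 °C | all else is in the flask from the start; the feed brings no volume worth counting | 15 h |

- elm (time / h: links / %, over-reaction product / %): 2.00: 24, 5; 4.00: 23, 12; 6.00: 21, 17; 8.00: 19, 19; 10.0: 17, 28; 12.0: 12, 31; 15.0: 7, 35
- birch (time / min: links / %, over-reaction product / %): 5.00: 2, 0; 15.0: 7, 3; 25.0: 9, 1; 40.0: 17, 0; 50.0: 16, 1; 80.0: 19, 4; 90.0: 17, 3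

(scatter of a reading: 1.5 percentage points)

- the earlier runs do not show what temperature does; that part of a forecast is a guess

1. the flask with the highest share of links in links plus over-reaction product ("all alike" if they lie within 1.5 percentage points) (zeta / alpha / beta / theta / all alike)
2. share of links in links plus over-reaction product at the end, zeta
3. share of links in links plus over-reaction product at the end, alpha
4. share of links in links plus over-reaction product at the end, beta
5. share of links in links plus over-reaction product at the end, theta

I built the flask up one process at a time. With the link-forming step by itself, S is 100%.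

Then I added over-reaction. In elm the product rose from 5% to 31% between 2.00 h and 12.0 h, while links stood near 20.0%. That gives the loss constant k, the fraction of links lost per hour, with a link of age a surviving as exp(−ka):

k = 0.130 h⁻¹

If every link dated from the start, beta, which repeats elm's recipe, would end at 14.2%.

The rest concerns making. Links plus product read 29.0% at 2.00 h, 45.0% at 10.0 h and 42.0% at 15.0 h. The last reading lay below the 90.0% at which second end groups were charged, so I supposed the protic impurity takes some of them. I let these readings set only the mean making time m, taking the making as over by 10.0 h as a working assumption and placing each batch at the middle of its interval: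

m = 2.55 h

For the additions I assumed each lot of first end groups waits m after entering, and for zeta, as a guess, that cold hours age nothing:

beta, exp(−k(t − m)): 19.8%
theta, averaged over the feed: 40.7%
alpha, averaged over the portions: 42.1%
zeta, the warm hours: 52.2%

So I put zeta first.

The forecast, whose figures differ from mine, named zeta, with 57% for zeta, 32% for alpha, 18% for beta and 29% for theta, reasoning that “the cold largely halts over-reaction for 10 h”.

The flasks gave zeta as highest, with zeta 56.6%, alpha 38.0%, beta 23.2% and theta 40.1%.

    first end groups + second end groups ⇌ links + by-product (K = 2.40, k = 19.0 M⁻¹ h⁻¹, Ea = 53.0 kJ mol⁻¹, ΔH = 10.0 kJ mol⁻¹)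
    second end groups + protic impurity → quenched reagent (k = 3.50 M⁻¹ h⁻¹, Ea = 51.0 kJ mol⁻¹)
    links → over-reaction product (k = 0.140 h⁻¹, Ea = 101 kJ mol⁻¹)
    second end groups ⇌ dormant form (K = 2.40, k = 0.850 h⁻¹, Ea = 89.0 kJ mol⁻¹, ΔH = −29.0 kJ mol⁻¹)
    (constants at 25 °C)

Put back through k, beta's share is an age of 11.2 h, where I had reckoned 12.5 h. The neighbouring flask is beta with 0.0060 M of first end groups. Keeping k and m, the same reckoning gave it beta's 19.8%, but the neighbouring flask gave 25.8%, an age of 10.4 h. At 15.0 h the neighbouring flask held links at 17.9%, over-reaction product at 51.7% and first end groups at 30.4%.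

All runs were computed with made-up constants; noise was put on by code.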